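In the red run, with starting complex dosed over 3.0 h and 0.67 equiv of incoming ligand, the reading at 5.00 d shows 19.4 % starting complex and 9.5 % complex with two exchanged. So 71.1 % of the charge stands in neither.

all flasks: starting complex 0.020 M (fed, over 3.0 h)
- red: incoming ligand 0.67 equiv; leaving ligand 2 equiv; run made earlier; the fed solution adds 0.25 times the starting volume
- green: incoming ligand 1.5 equiv; leaving ligand 2 equiv; run made earlier; the fed solution adds 0.25 times the starting volume
- blue: incoming ligand 1 equiv; leaving ligand 3 equiv; run made earlier; the fed solution adds 0.25 times the starting volume
- flask: incoming ligand 1.00 equiv; leaving ligand 2.00 equiv; the fed solution adds 0.25 times the starting volume; time 6.0 d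

- red (time / d: starting complex / %, complex with two exchanged / %): 0.625: 23.0, 10.1; 1.67: 20.5, 9.2; 3.00: 19.9, 10.3; 5.00: 19.4, 9.5
- green (time / d: starting complex / %, complex with two exchanged / %): 1.25: 8.2, 19.8; 2.50: 6.3, 16.3; 4.00: 7.4, 15.8; 5.00: 7.6, 14.8
- blue (time / d: starting complex / %, complex with two exchanged / %): 1.25: 15.1, 15.0; 2.50: 13.8, 14.0; 4.00: 12.8, 14.1; 5.00: 13.2, 14.2

(readings scatter by 0.5 percentage points)

- charges are per starting volume, the dose included; the dosed solution carries all of it
- what has gone from starting complex into another species counts as reacted, even if it can come back
- the reaction counts as stopped when no species that holds the starting complex changes by six tenths of a point or more over the second half of the time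

* which holds at 6.0 d: what has brought the reaction to rest, or that it has not come to rest (all of the starting complex has reacted / the incoming ligand has run out first / it is still moving)
* conversion of starting complex at 6.0 d
* amount of complex with two exchanged at 6.0 d, in percent of the starting complex charged
* amount of side product at 6.0 d, in percent of the starting complex charged

Two extreme versions of the new flask can be done in the head. Suppose each complex that reacts takes two ligands: then 50.0 % is two-exchanged, the same amount of starting complex stays, and nothing is unseen. Suppose instead that each takes one ligand and stops: then 100 % of the charge is unseen.

The blue run has the flask's ligand charge, though 3 equiv of leaving ligand against 2.00 equiv, and it stands near the second extreme. Its charge less the starting complex and the two-exchanged complex at 5.00 d, which I call the unseen share, is 72.6 %, and I expect about that in the flask.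

Not all of it need be side product, which I take to hold a ligand. After the two-exchanged complex has had its two ligands, the red run has 48.0 % of the charge in ligand to offer its unseen share. Each unseen complex holding ligand holds at least one, so by these readings about 23 percentage points or more of the red charge hold none. That reads as 1.19 per unit of the starting complex read in the red run. If that ligand-free part follows the starting complex, which is my assumption, scaling to the blue reading puts my side product for the flask at about 56.9 %, and lower if some unseen complex holds several ligands.

The forecast says the incoming ligand has run out first, with conversion 86.5 %, 14 % two-exchanged and 8 % side product, far below my figure, and it remarks: “This is the weakest estimate”.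

In the flask, the incoming ligand has run out first, with 0.0090 % of the charge of this limiting reagent remaining; conversion is 86.4 %, with 14.1 % two-exchanged and 39.9 % side product.

    starting complex + incoming ligand → leaving ligand + complex with one exchanged (k = 19.0 M⁻¹ h⁻¹)
    complex with one exchanged + incoming ligand → leaving ligand + complex with two exchanged (k = 40.0 M⁻¹ h⁻¹)
    complex with two exchanged + incoming ligand → leaving ligand + complex with three exchanged (k = 6.30 M⁻¹ h⁻¹)
    complex with one exchanged → side product (k = 0.380 h⁻¹)
    starting complex ⇌ dormant form (K = 1.60, k = 4.50 h⁻¹)

The dormant form, which holds no incoming ligand, stands at 21.8 % at 6.00 d. The unseen share, 72.6 % in the blue run, is 72.3 % in this flask. In the neighbour flask with 0.0050 M of starting complex, it is 83.0 %, of which side product is 58.9 %.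

Readings and results are calculated for an exercise.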